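**Strategy.** The target is read as a crossed dimer of two antipodal ε-viniferin halves: a C8b–C8d bond and two eight-membered carbocycles, each closed by a bond from C7 of one half to a resorcinol ring of the other. The route makes the two C7 electrophiles one after the other as p-quinone methides. The key step exploits the 4-hydroxyphenyl ring on C7b and the free resorcinol ring of unit A: base expels sulfinate from C7b and C10a adds 1,6 to the quinone methide, closing the last ring (C7b, C8b, C8d, C9d, C10d, C8a, C9a, C10a) and setting C7b. Its precursor is an octaphenol sulfone in which every other ring is in place.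

Key step: step 18

Labels: the resveratrol units are A to D. In each unit C7 carries the 4-oxyphenyl ring, called aryl ring A, B, C or D after its unit, and C8 is its neighbour. C9 to C14 are the carbons of the 3,5-dioxygenated ring, called resorcinol ring A, B, C or D (C9 on C8, oxygen on C11 and C13). Half Y is units A and D: C7a and C8a are C2 and C3 of a (2R,3R)-2,3-dihydrobenzofuran fused to resorcinol ring D. Half X is units C and B: the (2S,3S)-dihydrobenzofuran fused to resorcinol ring B. Target descriptors: 7aR,8aR,7bR,8bS,7cS,8cS,7dR,8dR.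

Assumption: the separation of racemate 12 on a chiral phase is counted as one step per antipode. Both antipodes are used, each being the co-fraction of the step that collects the other. Ketone 19 is taken as a purchasable compound.

Step 1
Reactants: 1 5-bromobenzene-1,3-diol
Product: 2 2-bromo-4,6-dihydroxybenzaldehyde
Conditions: POCl3, DMF, MeCN, 0 °C to rt; then H2O, 50 °C
Reagents that add atoms: N,N-dimethylformamide CN(C)C=O; water O
Why: Vilsmeier–Haack formylation should go to the ring carbon para to one hydroxyl and ortho to the other, which is less hindered than the carbon between the two hydroxyls.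

Step 2
Reactants: 2 2-bromo-4,6-dihydroxybenzaldehyde
Product: 3 2-bromo-6-hydroxy-4-(methoxymethoxy)benzaldehyde
Conditions: MOMCl, iPr2NEt, CH2Cl2, 0 °C
Reagents that add atoms: chloromethyl methyl ether COCCl
Why: The hydroxyl para to the formyl group is the more acidic one and is not held in the hydrogen bond to the carbonyl, so the Williamson-type O-alkylation should stop at the 4-ether.

Step 3
Reactants: 3 2-bromo-6-hydroxy-4-(methoxymethoxy)benzaldehyde
Product: 4 tert-butyl 3-bromo-2-formyl-5-(methoxymethoxy)phenyl carbonate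
Conditions: Boc2O, iPr2NEt, DMAP (cat.), THF, 0 °C
Reagents that add atoms: di-tert-butyl dicarbonate CC(C)(C)OC(=O)OC(=O)OC(C)(C)C
Why: DMAP-catalysed O-acylation of the remaining chelated phenol installs the carbonate that serves in step 6 as migrating group and leaving group.

Step 4
Reactants: 1 5-bromobenzene-1,3-diol
Product: 5 1-bromo-3,5-bis(tert-butyldimethylsilyloxy)benzene
Conditions: TBSCl, imidazole, DMF, rt
Reagents that add atoms: tert-butyldimethylsilyl chloride CC(C)(C)[Si](C)(C)Cl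
Why: Standard imidazole-mediated silylation of both phenols gives the fluoride-labile resorcinol unit.

Step 5
Reactants: 6 4-(benzyloxy)benzyl bromide; 7 tetrahydrothiophene
Product: 8 1-[4-(benzyloxy)benzyl]tetrahydrothiophenium bromide
Conditions: acetone, rt
Reagents that add atoms: none
Why: S-alkylation of the sulfide by the benzylic bromide (SN2) gives the sulfonium salt that is the ylide precursor.

Step 6
Reactants: 5 1-bromo-3,5-bis(tert-butyldimethylsilyloxy)benzene; 4 tert-butyl 3-bromo-2-formyl-5-(methoxymethoxy)phenyl carbonate; 8 1-[4-(benzyloxy)benzyl]tetrahydrothiophenium bromide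
Product: 12 racemic trans-2-[4-(benzyloxy)phenyl]-4-bromo-3-[3,5-bis(tert-butyldimethylsilyloxy)phenyl]-6-(methoxymethoxy)-2,3-dihydrobenzofuran, via arylmagnesium bromide 9 (not isolated), via o-quinone methide 10 (not isolated), via sulfonium ylide 11 (not isolated)
Conditions: 5, Mg, LiCl, THF, 40 °C; then 4, THF, −78 °C; then 8 + KN(SiMe3)2 (THF, −78 °C), warm to 0 °C
Reagents that add atoms: none
Why: Grignard addition to the aldehyde, O-to-O migration of the Boc group and β-elimination of tert-butyl carbonate should give o-quinone methide 10, ylide 11 adds 1,4 and the phenoxide displaces tetrahydrothiophene (5-exo-tet, formal [4+1] annulation), the betaine closing through the rotamer with the two aryl groups anti, which gives the trans ring.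

Step 7
Reactants: 12 racemic trans-dihydrobenzofuran bromide
Product: 13 (2S,3S)-2-[4-(benzyloxy)phenyl]-4-bromo-3-[3,5-bis(tert-butyldimethylsilyloxy)phenyl]-6-(methoxymethoxy)-2,3-dihydrobenzofuran
Conditions: preparative HPLC, amylose tris(3,5-dimethylphenylcarbamate) phase, hexane/iPrOH, rt; (2S,3S) fraction
Reagents that add atoms: none
Why: Chromatography on a chiral stationary phase separates the antipodes without forming a stereocenter; this fraction supplies units C and B (7cS,8cS), and the (2R,3R) antipode elutes as the second fraction.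

Step 8
Reactants: 12 racemic trans-dihydrobenzofuran bromide
Product: 14 (2R,3R)-2-[4-(benzyloxy)phenyl]-4-bromo-3-[3,5-bis(tert-butyldimethylsilyloxy)phenyl]-6-(methoxymethoxy)-2,3-dihydrobenzofuran
Conditions: preparative HPLC, amylose tris(3,5-dimethylphenylcarbamate) phase, hexane/iPrOH, rt; (2R,3R) fraction
Reagents that add atoms: none
Why: The second fraction of the same resolution on the chiral stationary phase supplies units A and D (7aR,8aR), so neither antipode is discarded.

Step 9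
Reactants: 13 (2S,3S)-bromide
Product: 16 (2S,3S)-2-[4-(benzyloxy)phenyl]-3-[3,5-bis(tert-butyldimethylsilyloxy)phenyl]-6-(methoxymethoxy)-2,3-dihydrobenzofuran-4-carbaldehyde, via aryllithium 15 (not isolated)
Conditions: n-BuLi, THF, −78 °C; DMF; aq. NH4Cl
Reagents that add atoms: N,N-dimethylformamide CN(C)C=O
Why: Bromine–lithium exchange is faster than any deprotonation at −78 °C and the aryllithium is formylated by DMF; the aldehyde carbon is C8b.

Step 10
Reactants: 14 (2R,3R)-bromide
Product: 18 (2R,3R)-2-[4-(benzyloxy)phenyl]-3-[3,5-bis(benzyloxy)phenyl]-4-bromo-6-(methoxymethoxy)-2,3-dihydrobenzofuran, via free resorcinol 17 (not isolated)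
Conditions: TBAF, THF, 0 °C; then BnBr, rt
Reagents that add atoms: benzyl bromide BrCc1ccccc1
Why: Fluoride cleaves both aryl silyl ethers and the ammonium phenoxides are benzylated in the same flask (Williamson ether synthesis), which moves resorcinol ring A from the fluoride-labile to the hydrogenolysis-labile protecting set.

Step 11
Reactants: 18 (2R,3R)-bromide with resorcinol ring A as bis(benzyl ether); 19 1-[4-(tert-butyldimethylsilyloxy)phenyl]ethanone
Product: 20 2-[(2R,3R)-2-[4-(benzyloxy)phenyl]-3-[3,5-bis(benzyloxy)phenyl]-6-(methoxymethoxy)-2,3-dihydrobenzofuran-4-yl]-1-[4-(tert-butyldimethylsilyloxy)phenyl]ethanone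
Conditions: Pd2(dba)3 (cat.), XPhos, K3PO4, toluene, 90 °C
Reagents that add atoms: none
Why: Palladium-catalysed α-arylation of the methyl ketone enolate should stop at monoarylation with the ortho-substituted bromide, and K3PO4 spares the aryl silyl ether; the new CH2 is C8d and the carbonyl carbon is C7d.

Step 12
Reactants: 20 half-Y ketone; 16 half-X aldehyde
Product: 21 enone with a C8d=C8b double bond (E/Z mixture): 2-(half-Y aryl)-3-(half-X aryl)-1-[4-(tert-butyldimethylsilyloxy)phenyl]prop-2-en-1-one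
Conditions: piperidine, AcOH (cat.), toluene, reflux, Dean–Stark
Reagents that add atoms: none
Why: Knoevenagel-type aldol condensation of the methylene activated by ketone and aryl ring with the aldehyde; the alkene geometry does not matter because both sp2 carbons become stereocenters in step 14.

Step 13
Reactants: 6 4-(benzyloxy)benzyl bromide; 22 sodium 4-methylbenzenesulfinate
Product: 23 1-(benzyloxy)-4-[(4-methylphenyl)sulfonylmethyl]benzene
Conditions: DMF, 60 °C
Reagents that add atoms: none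
Why: S-alkylation of the sulfinate (SN2) gives the benzylic sulfone that will deliver C7b together with aryl ring B.

Step 14
Reactants: 21 enone; 23 benzylic sulfone
Product: 26 keto sulfone (C7d ketone; C7b bearing aryl ring B as benzyl ether plus the p-tolylsulfonyl group; both C7b epimers; C8b and C8d configured as in 35), via sulfonyl carbanion 24 (not isolated), via potassium enolate 25 (not isolated)
Conditions: 23, KN(SiMe3)2, THF/DMPU, −78 °C; 21, −78 to −40 °C; AcOH, −78 °C
Reagents that add atoms: none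
Why: Michael addition of the sulfone-stabilised carbanion should set C8b by attack on the face opposite resorcinol ring C, which screens the other face of the styrene-type carbon, and kinetic protonation of enolate 25 on the open C14d side with the C8b substituent turned away from resorcinol ring A should set C8d, giving the unlike pair of the target.

Step 15
Reactants: 26 keto sulfone
Product: 28 C7d acetate of the keto sulfone reduction product (both C7d epimers), via carbinol 27 (not isolated)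
Conditions: NaBH4, THF/MeOH, 0 °C; then Ac2O, pyridine, DMAP, CH2Cl2, rt
Reagents that add atoms: acetic anhydride CC(=O)OC(C)=O
Why: Hydride reduction of the only ketone and acetylation of the carbinol install the leaving group at C7d, whose configuration is irrelevant because it becomes trigonal in step 16; C8d can no longer epimerise.

Step 16
Reactants: 28 C7d acetate
Product: 31 first eight-membered ring closed (C7d–C10c bond; resorcinol ring C and aryl ring D as free phenols; C7d, C8d, C8b as in 35), via triphenol acetate 29 (not isolated), via p-quinone methide 30 (not isolated)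
Conditions: TBAF, THF (2 mM), −20 to 0 °C
Reagents that add atoms: none
Why: Fluoride frees the three silylated phenols, the phenoxide of aryl ring D expels acetate (1,6-elimination) to give p-quinone methide 30 and C10c of the resorcinolate of resorcinol ring C adds 1,6 to C7d, only phenoxide rings being nucleophilic here and C7b being inert while aryl ring B is a benzyl ether; C8d–H eclipses the quinone methide (allylic strain) and the nucleophile arrives from the C8b side, which should place H7d anti to H8d.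

Step 17
Reactants: 31 pentabenzyl ether with the first eight-membered ring
Product: 32 octaphenol sulfone (aryl rings A, B, C, D and resorcinol rings A and C free; C13b and C13d oxygens as MOM ethers)
Conditions: H2 (1 atm), Pd/C, EtOAc/MeOH, rt
Reagents that add atoms: none
Why: Hydrogenolysis removes the five benzyl ethers and thereby unmasks resorcinol ring A and the phenol of aryl ring B, while the sulfone and the two MOM ethers are inert to these conditions.

Step 18
Reactants: 32 octaphenol sulfone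
Product: 34 13b,13d-bis-O-(methoxymethyl) ether of the target, via p-quinone methide 33 (not isolated)
Conditions: Cs2CO3, degassed DMF (2 mM), 0 °C to rt; aq. NH4Cl
Reagents that add atoms: none
Why: Cs2CO3 ionises the phenols, the phenoxide of aryl ring B expels 4-methylbenzenesulfinate from C7b in a vinylogous E1cB (1,6-elimination) to give p-quinone methide 33, and C10a of the resorcinolate of resorcinol ring A, ortho to one oxygen and para to the other, adds to C7b in an intramolecular 1,6-conjugate addition that rearomatises aryl ring B. The closest known reactions are the base-induced generation of quinone methides from hydroxybenzyl sulfones and the 1,6-addition of phenols and naphthols to p-quinone methides. The eight-membered ring (C7b, C8b, C8d, C9d, C10d, C8a, C9a, C10a) closes in an 8-exo-trig mode through the C7b–C10a bond. C7b is set under substrate control: the tether from C8d should span to C7b without an eclipsed ring torsion only when the C8b–C8d bond lies near the plane of the quinone methide, and resorcinol ring A then adds to the face away from resorcinol ring B and syn to H8b, which puts H7b cis to H8b (7bR). The step needs chemoselectivity among the arenes and speed against tautomerisation of 33 to the C7b=C8b stilbene: under base only phenoxide rings are nucleophilic, so C14d of the MOM-protected resorcinol ring D (which would give a five-membered ring) is silent, the free ortho carbon of resorcinol ring C is held away by the first eight-membered ring, and O-alkylation is reversible.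

Step 19
Reactants: 34 bis-MOM ether
Product: 35 CNP0224452.2
Conditions: HCl (3 M in MeOH), 40 °C
Reagents that add atoms: none
Why: Acid-catalysed acetal exchange with methanol removes the two aryl MOM ethers under conditions too mild to ionise the C7 methines, so no stereocenter is touched.

**Compound list**

1 | 5-bromobenzene-1,3-diol | Oc1cc(O)cc(Br)c1 | starting material
2 | 2-bromo-4,6-dihydroxybenzaldehyde | O=Cc1c(O)cc(O)cc1Br | intermediate
3 | 2-bromo-6-hydroxy-4-(methoxymethoxy)benzaldehyde | O=Cc1c(O)cc(OCOC)cc1Br | intermediate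
4 | tert-butyl 3-bromo-2-formyl-5-(methoxymethoxy)phenyl carbonate | O=Cc1c(OC(=O)OC(C)(C)C)cc(OCOC)cc1Br | intermediate
5 | 1-bromo-3,5-bis(tert-butyldimethylsilyloxy)benzene | CC(C)(C)[Si](C)(C)Oc1cc(Br)cc(O[Si](C)(C)C(C)(C)C)c1 | intermediate
6 | 4-(benzyloxy)benzyl bromide | BrCc1ccc(OCc2ccccc2)cc1 | starting material
7 | tetrahydrothiophene | C1CCSC1 | starting material
8 | 1-[4-(benzyloxy)benzyl]tetrahydrothiophenium bromide | [Br-].C1CC[S+](C1)Cc1ccc(OCc2ccccc2)cc1 | intermediate
9 | 3,5-bis(tert-butyldimethylsilyloxy)phenylmagnesium bromide | CC(C)(C)[Si](C)(C)Oc1cc([Mg]Br)cc(O[Si](C)(C)C(C)(C)C)c1 | intermediate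
10 | 5-bromo-6-[3,5-bis(tert-butyldimethylsilyloxy)benzylidene]-3-(methoxymethoxy)cyclohexa-2,4-dien-1-one (o-quinone methide) | O=C1C=C(OCOC)C=C(Br)C1=Cc1cc(O[Si](C)(C)C(C)(C)C)cc(O[Si](C)(C)C(C)(C)C)c1 | intermediate
11 | tetrahydrothiophenium 4-(benzyloxy)benzylide | C1CC[S+](C1)[CH-]c1ccc(OCc2ccccc2)cc1 | intermediate
12 | racemic trans-2-[4-(benzyloxy)phenyl]-4-bromo-3-[3,5-bis(tert-butyldimethylsilyloxy)phenyl]-6-(methoxymethoxy)-2,3-dihydrobenzofuran (1:1 mixture of the 2S,3S and 2R,3R antipodes) | CC(C)(C)[Si](C)(C)Oc1cc(O[Si](C)(C)C(C)(C)C)cc(c1)[C@H]1c2c(cc(OCOC)cc2Br)O[C@@H]1c1ccc(OCc2ccccc2)cc1.CC(C)(C)[Si](C)(C)Oc1cc(O[Si](C)(C)C(C)(C)C)cc(c1)[C@@H]1c2c(cc(OCOC)cc2Br)O[C@H]1c1ccc(OCc2ccccc2)cc1 | intermediate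
13 | (2S,3S)-2-[4-(benzyloxy)phenyl]-4-bromo-3-[3,5-bis(tert-butyldimethylsilyloxy)phenyl]-6-(methoxymethoxy)-2,3-dihydrobenzofuran | CC(C)(C)[Si](C)(C)Oc1cc(O[Si](C)(C)C(C)(C)C)cc(c1)[C@H]1c2c(cc(OCOC)cc2Br)O[C@@H]1c1ccc(OCc2ccccc2)cc1 | intermediate
14 | (2R,3R)-2-[4-(benzyloxy)phenyl]-4-bromo-3-[3,5-bis(tert-butyldimethylsilyloxy)phenyl]-6-(methoxymethoxy)-2,3-dihydrobenzofuran | CC(C)(C)[Si](C)(C)Oc1cc(O[Si](C)(C)C(C)(C)C)cc(c1)[C@@H]1c2c(cc(OCOC)cc2Br)O[C@H]1c1ccc(OCc2ccccc2)cc1 | intermediate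
15 | (2S,3S)-2-[4-(benzyloxy)phenyl]-3-[3,5-bis(tert-butyldimethylsilyloxy)phenyl]-6-(methoxymethoxy)-2,3-dihydrobenzofuran-4-yllithium | CC(C)(C)[Si](C)(C)Oc1cc(O[Si](C)(C)C(C)(C)C)cc(c1)[C@H]1c2c(cc(OCOC)cc2[Li])O[C@@H]1c1ccc(OCc2ccccc2)cc1 | intermediate
16 | (2S,3S)-2-[4-(benzyloxy)phenyl]-3-[3,5-bis(tert-butyldimethylsilyloxy)phenyl]-6-(methoxymethoxy)-2,3-dihydrobenzofuran-4-carbaldehyde | CC(C)(C)[Si](C)(C)Oc1cc(O[Si](C)(C)C(C)(C)C)cc(c1)[C@H]1c2c(cc(OCOC)cc2C=O)O[C@@H]1c1ccc(OCc2ccccc2)cc1 | intermediate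
17 | 5-[(2R,3R)-2-[4-(benzyloxy)phenyl]-4-bromo-6-(methoxymethoxy)-2,3-dihydrobenzofuran-3-yl]benzene-1,3-diol | Oc1cc(O)cc(c1)[C@@H]1c2c(cc(OCOC)cc2Br)O[C@H]1c1ccc(OCc2ccccc2)cc1 | intermediate
18 | (2R,3R)-2-[4-(benzyloxy)phenyl]-3-[3,5-bis(benzyloxy)phenyl]-4-bromo-6-(methoxymethoxy)-2,3-dihydrobenzofuran | c1ccccc1COc1cc(OCc2ccccc2)cc(c1)[C@@H]1c2c(cc(OCOC)cc2Br)O[C@H]1c1ccc(OCc2ccccc2)cc1 | intermediate
19 | 1-[4-(tert-butyldimethylsilyloxy)phenyl]ethanone | CC(=O)c1ccc(O[Si](C)(C)C(C)(C)C)cc1 | starting material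
20 | 2-[(2R,3R)-2-[4-(benzyloxy)phenyl]-3-[3,5-bis(benzyloxy)phenyl]-6-(methoxymethoxy)-2,3-dihydrobenzofuran-4-yl]-1-[4-(tert-butyldimethylsilyloxy)phenyl]ethanone | c1ccccc1COc1cc(OCc2ccccc2)cc(c1)[C@@H]1c2c(cc(OCOC)cc2CC(=O)c2ccc(O[Si](C)(C)C(C)(C)C)cc2)O[C@H]1c1ccc(OCc2ccccc2)cc1 | intermediate
21 | enone: C7d ketone with aryl ring D as TBS ether, C8d=C8b double bond (E/Z mixture), half Y (7aR,8aR, resorcinol ring A as bis(benzyl ether)) on C8d, half X (7cS,8cS, resorcinol ring C as bis(TBS ether)) on C8b | c1ccccc1COc1cc(OCc2ccccc2)cc(c1)[C@@H]1c2c(cc(OCOC)cc2C(=Cc2cc(OCOC)cc3O[C@H](c4ccc(OCc5ccccc5)cc4)[C@@H](c4cc(O[Si](C)(C)C(C)(C)C)cc(O[Si](C)(C)C(C)(C)C)c4)c23)C(=O)c2ccc(O[Si](C)(C)C(C)(C)C)cc2)O[C@H]1c1ccc(OCc2ccccc2)cc1 | intermediate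
22 | sodium 4-methylbenzenesulfinate | [Na+].[O-]S(=O)c1ccc(C)cc1 | starting material
23 | 1-(benzyloxy)-4-[(4-methylphenyl)sulfonylmethyl]benzene | Cc1ccc(cc1)S(=O)(=O)Cc1ccc(OCc2ccccc2)cc1 | intermediate
24 | potassium salt of the α-sulfonyl carbanion of 23 | [K+].Cc1ccc(cc1)S(=O)(=O)[CH-]c1ccc(OCc2ccccc2)cc1 | intermediate
25 | potassium enolate (C7d–O−, C7d=C8d) of the Michael adduct, C8b as in 35, C7b unassigned | c1ccccc1COc1cc(OCc2ccccc2)cc(c1)[C@@H]1c2c(cc(OCOC)cc2C(=C([O-])c2ccc(O[Si](C)(C)C(C)(C)C)cc2)[C@@H](C(c2ccc(OCc3ccccc3)cc2)S(=O)(=O)c2ccc(C)cc2)c2cc(OCOC)cc3O[C@H](c4ccc(OCc5ccccc5)cc4)[C@@H](c4cc(O[Si](C)(C)C(C)(C)C)cc(O[Si](C)(C)C(C)(C)C)c4)c23)O[C@H]1c1ccc(OCc2ccccc2)cc1.[K+] | intermediate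
26 | keto sulfone: C7d ketone (aryl ring D as TBS ether), C7b bearing aryl ring B (benzyl ether) and p-tolylsulfonyl (both epimers), C8b and C8d as in 35 | c1ccccc1COc1cc(OCc2ccccc2)cc(c1)[C@@H]1c2c(cc(OCOC)cc2[C@@H](C(=O)c2ccc(O[Si](C)(C)C(C)(C)C)cc2)[C@@H](C(c2ccc(OCc3ccccc3)cc2)S(=O)(=O)c2ccc(C)cc2)c2cc(OCOC)cc3O[C@H](c4ccc(OCc5ccccc5)cc4)[C@@H](c4cc(O[Si](C)(C)C(C)(C)C)cc(O[Si](C)(C)C(C)(C)C)c4)c23)O[C@H]1c1ccc(OCc2ccccc2)cc1 | intermediate
27 | C7d carbinol of 26 (both C7d epimers) | c1ccccc1COc1cc(OCc2ccccc2)cc(c1)[C@@H]1c2c(cc(OCOC)cc2[C@@H](C(O)c2ccc(O[Si](C)(C)C(C)(C)C)cc2)[C@@H](C(c2ccc(OCc3ccccc3)cc2)S(=O)(=O)c2ccc(C)cc2)c2cc(OCOC)cc3O[C@H](c4ccc(OCc5ccccc5)cc4)[C@@H](c4cc(O[Si](C)(C)C(C)(C)C)cc(O[Si](C)(C)C(C)(C)C)c4)c23)O[C@H]1c1ccc(OCc2ccccc2)cc1 | intermediate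
28 | C7d acetate of 27 | c1ccccc1COc1cc(OCc2ccccc2)cc(c1)[C@@H]1c2c(cc(OCOC)cc2[C@@H](C(OC(C)=O)c2ccc(O[Si](C)(C)C(C)(C)C)cc2)[C@@H](C(c2ccc(OCc3ccccc3)cc2)S(=O)(=O)c2ccc(C)cc2)c2cc(OCOC)cc3O[C@H](c4ccc(OCc5ccccc5)cc4)[C@@H](c4cc(O[Si](C)(C)C(C)(C)C)cc(O[Si](C)(C)C(C)(C)C)c4)c23)O[C@H]1c1ccc(OCc2ccccc2)cc1 | intermediate
29 | triphenol acetate: 28 without its three silyl groups (resorcinol ring C and aryl ring D free) | c1ccccc1COc1cc(OCc2ccccc2)cc(c1)[C@@H]1c2c(cc(OCOC)cc2[C@@H](C(OC(C)=O)c2ccc(O)cc2)[C@@H](C(c2ccc(OCc3ccccc3)cc2)S(=O)(=O)c2ccc(C)cc2)c2cc(OCOC)cc3O[C@H](c4ccc(OCc5ccccc5)cc4)[C@@H](c4cc(O)cc(O)c4)c23)O[C@H]1c1ccc(OCc2ccccc2)cc1 | intermediate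
30 | p-quinone methide at C7d (aryl ring D as cyclohexadienone, resorcinol ring C free) | c1ccccc1COc1cc(OCc2ccccc2)cc(c1)[C@@H]1c2c(cc(OCOC)cc2[C@@H](C=C2C=CC(=O)C=C2)[C@@H](C(c2ccc(OCc3ccccc3)cc2)S(=O)(=O)c2ccc(C)cc2)c2cc(OCOC)cc3O[C@H](c4ccc(OCc5ccccc5)cc4)[C@@H](c4cc(O)cc(O)c4)c23)O[C@H]1c1ccc(OCc2ccccc2)cc1 | intermediate
31 | first eight-membered ring closed (C7d–C10c bond): resorcinol ring C and aryl ring D free, five benzyl ethers, two MOM ethers, C7b sulfone (both epimers); C7d, C8d, C8b as in 35 | c1ccccc1COc1cc(OCc2ccccc2)cc(c1)[C@@H]1c2c(cc(OCOC)cc2[C@H]2[C@H](c3ccc(O)cc3)c3c(O)cc(O)cc3[C@H]3c4c(cc(OCOC)cc4[C@@H]2C(c2ccc(OCc5ccccc5)cc2)S(=O)(=O)c2ccc(C)cc2)O[C@@H]3c2ccc(OCc3ccccc3)cc2)O[C@H]1c1ccc(OCc2ccccc2)cc1 | intermediate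
32 | octaphenol sulfone: 31 without its five benzyl groups | Oc1cc(O)cc(c1)[C@@H]1c2c(cc(OCOC)cc2[C@H]2[C@H](c3ccc(O)cc3)c3c(O)cc(O)cc3[C@H]3c4c(cc(OCOC)cc4[C@@H]2C(c2ccc(O)cc2)S(=O)(=O)c2ccc(C)cc2)O[C@@H]3c2ccc(O)cc2)O[C@H]1c1ccc(O)cc1 | intermediate
33 | p-quinone methide at C7b (aryl ring B as cyclohexadienone, resorcinol ring A free) | Oc1cc(O)cc(c1)[C@@H]1c2c(cc(OCOC)cc2[C@H]2[C@H](c3ccc(O)cc3)c3c(O)cc(O)cc3[C@H]3c4c(cc(OCOC)cc4[C@@H]2C=C2C=CC(=O)C=C2)O[C@@H]3c2ccc(O)cc2)O[C@H]1c1ccc(O)cc1 | intermediate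
34 | 13b,13d-bis-O-(methoxymethyl) ether of the target (7aR,8aR,7bR,8bS,7cS,8cS,7dR,8dR) | Oc1ccc([C@@H]2c3c(O)cc(O)cc3[C@@H]3c4c(cc(OCOC)cc4[C@H]4[C@H](c5ccc(O)cc5)c5c(O)cc(O)cc5[C@H]5c6c(cc(OCOC)cc6[C@H]24)O[C@@H]5c2ccc(O)cc2)O[C@H]3c2ccc(O)cc2)cc1 | intermediate
35 | CNP0224452.2 (7aR,8aR,7bR,8bS,7cS,8cS,7dR,8dR) | Oc1ccc([C@@H]2c3c(O)cc(O)cc3[C@@H]3c4c(cc(O)cc4[C@H]4[C@H](c5ccc(O)cc5)c5c(O)cc(O)cc5[C@H]5c6c(cc(O)cc6[C@H]24)O[C@@H]5c2ccc(O)cc2)O[C@H]3c2ccc(O)cc2)cc1 | target

**Count.** Total: 19 steps. Longest linear sequence: 14 steps (1, 2, 3, 6, 8, 10, 11, 12, 14, 15, 16, 17, 18, 19).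

**Steps most likely to fail**

Step 18 (key step). Base may remove H8b from quinone methide 33 and so tautomerise it to the C7b=C8b stilbene faster than the strained ring closes, or resorcinol ring A may add to the other face of C7b. The fallback sets out from 32. In NaHCO3-buffered MeCN/H2O the quinone methide should be trapped by water (1,6-hydration) to give the p-hydroxybenzylic carbinol F1. A chiral phosphoric acid (3,3'-bis(2,4,6-triisopropylphenyl)-1,1'-binaphthyl-2,2'-diyl hydrogen phosphate, the antipode matched to the substrate; CH2Cl2, 4 Å sieves, 0 °C) then re-forms the quinone methide without base and guides the addition of resorcinol ring A. Only free-phenol rings react with this weak acid, so the MOM-protected resorcinol ring D stays out. The fallback comes back at 34.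

Step 16. The first quinone methide 30 may tautomerise to the C7d=C8d stilbene or oligomerise before the medium ring closes, or H7d may end syn to H8d. The fallback sets out from 26. Reduction with NaBH4 gives carbinol 27, which is isolated this time, and TBAF/AcOH gives the tetraol F2. Diphenyl phosphate (cat., CH2Cl2, 0 °C to rt) then dehydrates the p-hydroxybenzylic alcohol to the quinone methide under acid catalysis and resorcinol ring C closes the ring. The fallback comes back at 31.

Step 14. The hindered α,β-diaryl enone may undergo 1,2-addition or retro-Michael reaction, and facial control at C8b or the protonation at C8d may be poor. The fallback sets out from 16 and 23. Addition of carbanion 24 to aldehyde 16 gives the β-hydroxy sulfone F3, which is dehydrated (MsCl, Et3N; then DBU) to the vinyl sulfone F4. The potassium enolate of ketone 20 then adds to C8b of F4 (Michael addition that forms the C8b–C8d bond instead of the C8b–C7b bond), and protonation at C7b brings the route back at 26.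

Further compounds
F1 | step 18 | C7b carbinol of the octaphenol (hydroxyl in place of the sulfonyl group of 32, both C7b epimers) | Oc1cc(O)cc(c1)[C@@H]1c2c(cc(OCOC)cc2[C@H]2[C@H](c3ccc(O)cc3)c3c(O)cc(O)cc3[C@H]3c4c(cc(OCOC)cc4[C@@H]2C(O)c2ccc(O)cc2)O[C@@H]3c2ccc(O)cc2)O[C@H]1c1ccc(O)cc1
F2 | step 16 | tetraol: carbinol 27 without its three silyl groups | c1ccccc1COc1cc(OCc2ccccc2)cc(c1)[C@@H]1c2c(cc(OCOC)cc2[C@@H](C(O)c2ccc(O)cc2)[C@@H](C(c2ccc(OCc3ccccc3)cc2)S(=O)(=O)c2ccc(C)cc2)c2cc(OCOC)cc3O[C@H](c4ccc(OCc5ccccc5)cc4)[C@@H](c4cc(O)cc(O)c4)c23)O[C@H]1c1ccc(OCc2ccccc2)cc1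
F3 | step 14 | β-hydroxy sulfone from 16 and 23 (diastereomer mixture at the two new carbons) | Cc1ccc(cc1)S(=O)(=O)C(C(O)c1cc(OCOC)cc2O[C@H](c3ccc(OCc4ccccc4)cc3)[C@@H](c3cc(O[Si](C)(C)C(C)(C)C)cc(O[Si](C)(C)C(C)(C)C)c3)c12)c1ccc(OCc2ccccc2)cc1
F4 | step 14 | vinyl sulfone with a C8b=C7b double bond (E/Z mixture) | Cc1ccc(cc1)S(=O)(=O)C(=Cc1cc(OCOC)cc2O[C@H](c3ccc(OCc4ccccc4)cc3)[C@@H](c3cc(O[Si](C)(C)C(C)(C)C)cc(O[Si](C)(C)C(C)(C)C)c3)c12)c1ccc(OCc2ccccc2)cc1
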